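## Structural features

The target is an achiral, fully unsaturated assembly of four rings: a 7-hydroxy-5-methylchromone (benzo ring A fused to 4-pyranone ring B), a resorcinol ring C bonded through C1' to C2 of ring B, and a 4-hydroxy-2-pyranone ring D attached to C6' of ring C through one CH2 group. There is no stereocentre. The C2–C1' axis is flanked on ring C by the C2' hydroxyl and the C6' methylene but on the chromone side only by O1 and C3–H, so no configurationally stable axis has to be set. Ring C is 1,2,3,5-tetrasubstituted, and ring A carries methyl at C5, hydroxyl at C7 and the ring oxygen at C8a around the ketone-bearing C4a, which is an orcinol pattern. The fragile parts are ring D (an acidic vinylogous acid, nucleophilic at C3'' and open to ring cleavage by hard nucleophiles), the doubly activated CH2 between rings C and D, the chromone (opened by hydroxide) and the electron-rich polyphenol as a whole. The real difficulty is regiochemical: four phenolic oxygens sit on two benzene rings, and an ortho oxygen of either ring A or ring C could close a pyranone or furan ring onto the three-carbon bridge. The key step uses the fact that C5(CH3)–C4a(C=O) is the two-carbon unit of a but-2-ynoyl group and C6–C7(O)–C8–C8a(O) is the four-carbon unit of a 1,1-dialkoxy-3-silyloxybutadiene. Ring A can therefore be made by a [4+2] benzannulation that leaves the C8a oxygen ortho to the ketone, next to an intact aryl alkyne ready to close ring B.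

## Logic of the disconnections

**22 to 21.** The last operation removes the three O–CH3 bonds at the C2', C4' and C4'' oxygens of 21; no skeletal bond is involved. These ethers are kept to the end because a free C2' hydroxyl or a free ring D enol would attack the ynone of the earlier intermediates. The gain is that every compound before 22 is neutral and free of acidic O–H at these positions. The forward step needs a reagent that cleaves two aryl methyl ethers and one vinylogous ester methyl ether without harming rings B and D.

**21 to 19.** Ring B is opened at O1–C2, leading back through 20 to 19, in which C2, C3 and C4 form an ynone between the two arenes. The cut is placed there because closure is a heteroatom addition that needs no new carbon–carbon bond. The forward step must deliver the oxygen to C2 (six-membered ring) and not to C3 (five-membered ring), and only the ring A oxygen may react. The first demand is met by the amine relay through 20, the second by the methyl ethers on ring C.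

**19 to 18.** The two compounds differ only in the O–CH3 bond on the C8a oxygen. The methyl group is accepted in 18 because the cycloaddition delivers this oxygen as a methyl ether. The forward step must remove one methyl ether out of four, which chelation to the neighbouring ketone makes possible.

**18 to 14 and 15.** The bonds C5–C6 and C4a–C8a of ring A are cut together. This removes a whole tetrasubstituted benzene ring and gives 14, a linear diynone, and 15, a four-carbon diene. Mapping diene C4 to C6, C3 to C7, C2 to C8 and C1 to C8a, and the alkyne β- and α-carbons to C5 and C4a, reproduces the substitution of 18 exactly. The forward step has to select the methyl-substituted alkyne of 14 over the aryl-substituted one and add in a single orientation.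

**14 to 11 and 12.** The bond between the ketone carbon and the aryl-substituted alkyne is cut, giving the terminal alkyne 11 and the four-carbon acid 12, which is used through 13. The cut is made on this side so that the short, volatile fragment is the acyl donor and the valuable fragment is only a terminal alkyne. The forward step must form the ynone without strong base, which the CH2 group and ring D of 11 would not survive.

**11 to 8 and 9.** The C1'–C(sp) bond is cut, through 10, to the aryl iodide 8 and the silylated acetylene 9. An iodide is chosen over a bromide because the carbon to be alkynylated lies between two ortho substituents on a donor-rich ring. The forward steps are a cross-coupling and a desilylation that leave the lactone untouched.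

**8 to 6.** The O–CH3 bond on the ring D oxygen is cut (8 to 7), and then the lactone bond O1''–C2'' (7 to 6). Ring D becomes an open 3,5-dioxo ester, and the only demand is lactonization of the C5 enol onto the ester.

**6 to 2 and 3.** The C4–C5 bond of the hexanoate chain is cut, between the terminal carbon of 3 (used as 5) and the carboxyl carbon of 2 (used as 4). This divides the chain into a purchasable C4 unit and an arylacetic acid. The forward step must achieve C-acylation at the terminal carbon of the dianion in the presence of the enolizable CH2 of 4.

**2 to 1.** The C–I bond is cut. The forward iodination has to take the position ortho to the CH2 group (para to one methoxy group) and not the position between the two methoxy groups.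

## Other disconnections considered

**Alternative 1:** The cut is the C1'–C6' bond of ring C in the 7-O-methyl ether A2, with C2', C4' and C6' hidden as the central 4-pyranone of the tris-heterocycle A1. In the forward sense KOH in methanol would open that pyranone, and the C1' carbanion would add to the C6' carbonyl and dehydrate to the resorcinol.

- In favour: the step imitates polyketide folding and makes ring C with both hydroxyls already free. A2 then needs only one ether cleavage, which is better than the three operations that follow the key step of the chosen plan.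
- Against: once A1 is opened, four methylene groups flank three carbonyls. The CH2 next to ring D can attack the C2' carbonyl and give a regioisomeric resorcinol. Hydroxide can also open ring B and the lactone of ring D. A1 itself would need two lateral acylations between three heterocycles, which is expected to take longer than the seven steps to 14.
- Comparison: on structure, both plans close a benzene ring late. On mechanism, the alternative relies on a thermodynamic choice among several enolates in strong base, whereas the chosen plan fixes ring C by purchase and ring A by the polarity of one neutral cycloaddition. On step economy, the alternative is better after the key step and probably worse before it.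

**Alternative 2:** Four bonds of ring C are cut (C5'–C6', C2'–C3', C4'–C5', C1'–C2'), leading to the diazo enone A3 and ethoxyacetylene A4. In the forward sense a Wolff rearrangement of A3 would give a ketene function that takes up A4 by [2+2] addition, four-electron ring opening and six-electron ring closure to the phenol A5 (Danheiser benzannulation).

- In favour: every substituent position of ring C is fixed by the mechanism, and the plan is convergent. A5 reaches the target by a single cleavage of one ethyl and two methyl ethers, which is better than the chosen plan after the key step and equal to it in the number of ether bonds cleaved.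
- Against: A3 needs a trisubstituted alkene of defined (E) geometry and a diazo transfer on a substrate that already carries rings A, B and D. The chromone and 2-pyranone chromophores have photochemistry of their own under the irradiation that the Wolff step usually needs. The electrocyclization must form the hindered C1'–C2' bond next to the chromone.
- Comparison: on structure, regiocontrol of ring C is the equal of the chosen plan, where it is bought with the starting arene. On mechanism, a photochemical pericyclic cascade with reactive ketene intermediates is less forgiving than a thermal cycloaddition and standard couplings. On step economy, it is shorter at the end and longer and less certain at the start.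

**Alternative 3:** The cut is C4a–C5 of ring A in A7, which is the same compound as 21. The precursor is the 4-pyranone A6 carrying a 2,4-dioxopentyl chain. Mild base would let the pyranone carbon that becomes C4a attack the terminal ketone, and dehydration would give the chromone.

- In favour: ring B is present from the start, so the question of six- versus five-membered oxygen closure and the chelation-controlled demethylation both disappear, which is better than the chosen plan. The C7 hydroxyl arises free, and the end-game is identical to the chosen one, so on that point the two are equal.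
- Against: the dioxopentyl chain of A6 would have to be attached by lateral carbanion acylation next to ring B while the CH2 between rings C and D is comparably acidic. The aryl-substituted 4-pyranone core would itself need a triketone or diynone precursor. The enolized diketone can also add through oxygen to the pyranone, or the pyranone can be opened by base.
- Comparison: on structure, both plans make ring A last and meet at 21. On mechanism, the aldol is simple but depends on one enolate among several, whereas the cycloaddition depends on one alkyne among two. On step economy, the alternative saves two steps after ring A formation but is expected to lose them in assembling A6.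

Key step: step 8

Remark on the chemistry: diene 15 is treated as a purchasable, moisture-sensitive reagent that is distilled before use; all compounds of the route are achiral.

## Route

Step 1
Reactants: 1 2-(3,5-dimethoxyphenyl)acetic acid
Product: 2 2-(2-iodo-3,5-dimethoxyphenyl)acetic acid
Conditions: N-iodosuccinimide (1.05 equiv), CF3CO2H (cat.), MeCN, 0 °C to rt
Reagents that add atoms: N-iodosuccinimide, O=C1CCC(=O)N1I
Why: Electrophilic aromatic iodination of a 1,3-dimethoxyarene; C2 is para to one methoxy group and ortho to the other and is less crowded than C4 between the two methoxy groups, and one equivalent of reagent limits di-iodination. The iodide is chosen over the bromide because the later alkynylation occurs at a carbon between two ortho substituents.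

Step 2
Reactants: 2 2-(2-iodo-3,5-dimethoxyphenyl)acetic acid; 3 methyl acetoacetate
Product: 6 methyl 6-(2-iodo-3,5-dimethoxyphenyl)-3,5-dioxohexanoate, via acyl imidazolide 4 (not isolated), via dilithio acetoacetate dianion 5 (not isolated)
Conditions: 2, 1,1'-carbonyldiimidazole, THF, rt (gives 4); separately 3 (3 equiv), LiN(iPr)2 (6 equiv), THF, 0 °C (gives 5); 4 added to 5 at −78 °C, then to −20 °C; aq. HCl
Reagents that add atoms: none
Why: Claisen-type acylation of the acetoacetate dianion at its terminal carbon by an N-acylimidazole made in the same operation. The excess of dianion takes up the proton of the more acidic tricarbonyl product and any α-deprotonation of 4, and LiN(iPr)2 is used so that no alkyllithium can exchange with the aryl iodide.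

Step 3
Reactants: 6 methyl 6-(2-iodo-3,5-dimethoxyphenyl)-3,5-dioxohexanoate
Product: 7 4-hydroxy-6-[(2-iodo-3,5-dimethoxyphenyl)methyl]-2H-pyran-2-one
Conditions: DBU, toluene, 90 °C; aq. HCl
Reagents that add atoms: none
Why: Base-mediated lactonization of a 3,5-dioxo ester: the C5 enol oxygen attacks the ester carbonyl, methanol is lost and the 4-hydroxy-2-pyranone forms as its stable enolate salt.

Step 4
Reactants: 7 4-hydroxy-6-[(2-iodo-3,5-dimethoxyphenyl)methyl]-2H-pyran-2-one
Product: 8 6-[(2-iodo-3,5-dimethoxyphenyl)methyl]-4-methoxy-2H-pyran-2-one
Conditions: Me2SO4, K2CO3, acetone, rt to 50 °C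
Reagents that add atoms: dimethyl sulfate, COS(=O)(=O)OC
Why: O-Alkylation of the vinylogous acid with a hard methylating agent and a weak base favours the 4-methoxy-2-pyranone over the 2-methoxy-4-pyranone and over C-methylation. The ether masks the acidic, C3''-nucleophilic enol for the palladium and cycloaddition steps.

Step 5
Reactants: 8 6-[(2-iodo-3,5-dimethoxyphenyl)methyl]-4-methoxy-2H-pyran-2-one; 9 ethynyl(trimethyl)silane
Product: 10 6-({3,5-dimethoxy-2-[(trimethylsilyl)ethynyl]phenyl}methyl)-4-methoxy-2H-pyran-2-one
Conditions: PdCl2(PPh3)2 (cat.), CuI (cat.), Et3N, THF, 50 °C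
Reagents that add atoms: none
Why: Sonogashira coupling; the aryl iodide adds readily to zerovalent palladium despite the donor groups and the two ortho substituents, and the silyl group prevents double coupling and oxidative dimerization of the alkyne.

Step 6
Reactants: 10 6-({3,5-dimethoxy-2-[(trimethylsilyl)ethynyl]phenyl}methyl)-4-methoxy-2H-pyran-2-one
Product: 11 6-[(2-ethynyl-3,5-dimethoxyphenyl)methyl]-4-methoxy-2H-pyran-2-one
Conditions: Bu4NF, AcOH, THF, 0 °C
Reagents that add atoms: none
Why: Fluoride-induced protodesilylation of an alkynylsilane; buffering with acetic acid keeps the medium from deprotonating the doubly activated CH2 group or opening the lactone.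

Step 7
Reactants: 11 6-[(2-ethynyl-3,5-dimethoxyphenyl)methyl]-4-methoxy-2H-pyran-2-one; 12 but-2-ynoic acid
Product: 14 1-{2,4-dimethoxy-6-[(4-methoxy-2-oxo-2H-pyran-6-yl)methyl]phenyl}hexa-1,4-diyn-3-one, via but-2-ynoyl chloride 13 (not isolated)
Conditions: 12, (COCl)2, DMF (cat.), CH2Cl2, 0 °C to rt; then 11, PdCl2(PPh3)2 (cat.), CuI (cat.), Et3N, THF, rt
Reagents that add atoms: none
Why: Acyl Sonogashira coupling of a terminal alkyne with an acid chloride made in the same flask gives the cross-conjugated diynone under mild amine base, without any strong base that ring D and its CH2 group would not tolerate. The acid chloride 13 has no α-hydrogen, so ketene formation cannot compete.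

Step 8
Reactants: 14 1-{2,4-dimethoxy-6-[(4-methoxy-2-oxo-2H-pyran-6-yl)methyl]phenyl}hexa-1,4-diyn-3-one; 15 1,1-dimethoxy-3-(trimethylsilyloxy)buta-1,3-diene
Product: 18 3-{2,4-dimethoxy-6-[(4-methoxy-2-oxo-2H-pyran-6-yl)methyl]phenyl}-1-(4-hydroxy-2-methoxy-6-methylphenyl)prop-2-yn-1-one, via cyclohexadiene cycloadduct 16 (not isolated), via aryl trimethylsilyl ether 17 (not isolated)
Conditions: 15 (1.5–2 equiv), toluene, 0 °C to rt (to 50 °C if slow); then 1 M HCl, THF, rt
Reagents that add atoms: none
Why: The step is a normal-demand Diels–Alder benzannulation of an acetylenic ketone with an electron-rich 1,1-dialkoxy-3-silyloxybutadiene, the known way from alkynyl ketones and esters to resorcinol monoethers. Bond formation is asynchronous: the CH2 terminus of 15, which carries the largest HOMO coefficient, attacks the methyl-bearing β-carbon of the ynone (C5–C6), and the ketene acetal carbon then bonds to the α-carbon (C4a–C8a). Ring A is thus closed as a six-membered ring in [4+2] cycloaddition mode, giving the cyclohexa-1,4-diene 16. 1,4-Elimination of methanol from 16 (C8a–OMe and C6–H) aromatizes the ring to 17, and dilute acid cleaves the aryl silyl ether to the C7 phenol of 18. No stereocentre is formed, since the two sp3 carbons of 16 disappear on aromatization. Site selectivity between the two alkynes is needed: the aryl-substituted alkyne is deactivated by push–pull conjugation with the 2,4-dimethoxyphenyl donor and its β-carbon lies between two ortho substituents, whereas the but-2-ynoyl alkyne carries only a methyl group. Orientation follows from polarity (nucleophilic diene terminus to electrophilic β-carbon), which places methoxy ortho and silyloxy para to the ketone. The methyl ethers on rings C and D leave no O–H to protonate the ketene acetal, and the new electron-rich aryl ketone makes the remaining alkyne of 18 a poorer dienophile, which guards against a second addition.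

Step 9
Reactants: 18 3-{2,4-dimethoxy-6-[(4-methoxy-2-oxo-2H-pyran-6-yl)methyl]phenyl}-1-(4-hydroxy-2-methoxy-6-methylphenyl)prop-2-yn-1-one
Product: 19 1-(2,4-dihydroxy-6-methylphenyl)-3-{2,4-dimethoxy-6-[(4-methoxy-2-oxo-2H-pyran-6-yl)methyl]phenyl}prop-2-yn-1-one
Conditions: BCl3 (3 equiv), CH2Cl2, −78 to 0 °C; aq. NaHCO3
Reagents that add atoms: none
Why: Chelation-controlled ether cleavage: BCl3 bridges the ketone oxygen and the ortho methoxy oxygen in a six-membered chelate and chloride removes that methyl group, while the ring C and ring D ethers have no such chelate. Any chloride adduct across the ynone (a β-chloro enone) is still a competent substrate for the ring closure of step 10.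

Step 10
Reactants: 19 1-(2,4-dihydroxy-6-methylphenyl)-3-{2,4-dimethoxy-6-[(4-methoxy-2-oxo-2H-pyran-6-yl)methyl]phenyl}prop-2-yn-1-one
Product: 21 2-{2,4-dimethoxy-6-[(4-methoxy-2-oxo-2H-pyran-6-yl)methyl]phenyl}-7-hydroxy-5-methyl-4H-chromen-4-one, via diethylamino enone 20 (not isolated)
Conditions: Et2NH (3 equiv), EtOH, rt to 50 °C
Reagents that add atoms: none
Why: Amine-mediated cyclization of an ortho-hydroxyaryl ynone: conjugate addition of Et2NH gives enaminone 20, and the only ortho phenol oxygen then displaces the amine at the β-carbon by addition–elimination. Ring B therefore closes in the 6-endo sense and the 5-exo path to an aurone is avoided. The ring C oxygens are still methylated and cannot compete, and the small excess of amine at low temperature spares the 4-methoxy-2-pyranone.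

Step 11
Reactants: 21 2-{2,4-dimethoxy-6-[(4-methoxy-2-oxo-2H-pyran-6-yl)methyl]phenyl}-7-hydroxy-5-methyl-4H-chromen-4-one
Product: 22 2-{2,4-dihydroxy-6-[(4-hydroxy-2-oxo-2H-pyran-6-yl)methyl]phenyl}-7-hydroxy-5-methyl-4H-chromen-4-one
Conditions: BBr3 (excess), CH2Cl2, −78 °C to rt; MeOH, then H2O
Reagents that add atoms: none
Why: Ether cleavage by a strong Lewis acid: BBr3 complexes the two aryl methyl ethers and the carbonyl-activated ring D methyl ether, and bromide removes the methyl groups. The chromone and 2-pyranone cores tolerate the reagent, and no ynone is left for the freed C2' hydroxyl or ring D enol to attack.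

## Compound list

1 | 2-(3,5-dimethoxyphenyl)acetic acid | COc1cc(CC(=O)O)cc(OC)c1 | starting material
2 | 2-(2-iodo-3,5-dimethoxyphenyl)acetic acid | COc1cc(OC)c(I)c(CC(=O)O)c1 | intermediate
3 | methyl acetoacetate (methyl 3-oxobutanoate) | COC(=O)CC(C)=O | starting material
4 | 1-(1H-imidazol-1-yl)-2-(2-iodo-3,5-dimethoxyphenyl)ethan-1-one | COc1cc(OC)c(I)c(CC(=O)n2ccnc2)c1 | intermediate
5 | dilithium dianion of methyl acetoacetate | [Li+].[Li+].COC(=O)[CH-]C(=O)[CH2-] | intermediate
6 | methyl 6-(2-iodo-3,5-dimethoxyphenyl)-3,5-dioxohexanoate | COC(=O)CC(=O)CC(=O)Cc1cc(OC)cc(OC)c1I | intermediate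
7 | 4-hydroxy-6-[(2-iodo-3,5-dimethoxyphenyl)methyl]-2H-pyran-2-one | COc1cc(OC)c(I)c(Cc2cc(O)cc(=O)o2)c1 | intermediate
8 | 6-[(2-iodo-3,5-dimethoxyphenyl)methyl]-4-methoxy-2H-pyran-2-one | COc1cc(OC)c(I)c(Cc2cc(OC)cc(=O)o2)c1 | intermediate
9 | ethynyl(trimethyl)silane | C#C[Si](C)(C)C | starting material
10 | 6-({3,5-dimethoxy-2-[(trimethylsilyl)ethynyl]phenyl}methyl)-4-methoxy-2H-pyran-2-one | COc1cc(OC)c(C#C[Si](C)(C)C)c(Cc2cc(OC)cc(=O)o2)c1 | intermediate
11 | 6-[(2-ethynyl-3,5-dimethoxyphenyl)methyl]-4-methoxy-2H-pyran-2-one | COc1cc(OC)c(C#C)c(Cc2cc(OC)cc(=O)o2)c1 | intermediate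
12 | but-2-ynoic acid | CC#CC(=O)O | starting material
13 | but-2-ynoyl chloride | CC#CC(=O)Cl | intermediate
14 | 1-{2,4-dimethoxy-6-[(4-methoxy-2-oxo-2H-pyran-6-yl)methyl]phenyl}hexa-1,4-diyn-3-one | CC#CC(=O)C#Cc1c(OC)cc(OC)cc1Cc1cc(OC)cc(=O)o1 | intermediate
15 | 1,1-dimethoxy-3-(trimethylsilyloxy)buta-1,3-diene | COC(OC)=CC(=C)O[Si](C)(C)C | starting material
16 | 1-[6,6-dimethoxy-2-methyl-4-(trimethylsilyloxy)cyclohexa-1,4-dien-1-yl]-3-{2,4-dimethoxy-6-[(4-methoxy-2-oxo-2H-pyran-6-yl)methyl]phenyl}prop-2-yn-1-one | CC1=C(C(=O)C#Cc2c(OC)cc(OC)cc2Cc2cc(OC)cc(=O)o2)C(OC)(OC)C=C(O[Si](C)(C)C)C1 | intermediate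
17 | 3-{2,4-dimethoxy-6-[(4-methoxy-2-oxo-2H-pyran-6-yl)methyl]phenyl}-1-[2-methoxy-6-methyl-4-(trimethylsilyloxy)phenyl]prop-2-yn-1-one | Cc1cc(O[Si](C)(C)C)cc(OC)c1C(=O)C#Cc1c(OC)cc(OC)cc1Cc1cc(OC)cc(=O)o1 | intermediate
18 | 3-{2,4-dimethoxy-6-[(4-methoxy-2-oxo-2H-pyran-6-yl)methyl]phenyl}-1-(4-hydroxy-2-methoxy-6-methylphenyl)prop-2-yn-1-one | Cc1cc(O)cc(OC)c1C(=O)C#Cc1c(OC)cc(OC)cc1Cc1cc(OC)cc(=O)o1 | intermediate
19 | 1-(2,4-dihydroxy-6-methylphenyl)-3-{2,4-dimethoxy-6-[(4-methoxy-2-oxo-2H-pyran-6-yl)methyl]phenyl}prop-2-yn-1-one | Cc1cc(O)cc(O)c1C(=O)C#Cc1c(OC)cc(OC)cc1Cc1cc(OC)cc(=O)o1 | intermediate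
20 | (E)-3-(diethylamino)-1-(2,4-dihydroxy-6-methylphenyl)-3-{2,4-dimethoxy-6-[(4-methoxy-2-oxo-2H-pyran-6-yl)methyl]phenyl}prop-2-en-1-one | CCN(CC)/C(=C/C(=O)c1c(C)cc(O)cc1O)c1c(OC)cc(OC)cc1Cc1cc(OC)cc(=O)o1 | intermediate
21 | 2-{2,4-dimethoxy-6-[(4-methoxy-2-oxo-2H-pyran-6-yl)methyl]phenyl}-7-hydroxy-5-methyl-4H-chromen-4-one | Cc1cc(O)cc2oc(-c3c(OC)cc(OC)cc3Cc3cc(OC)cc(=O)o3)cc(=O)c12 | intermediate
22 | 2-{2,4-dihydroxy-6-[(4-hydroxy-2-oxo-2H-pyran-6-yl)methyl]phenyl}-7-hydroxy-5-methyl-4H-chromen-4-one | Cc1cc(O)cc2oc(-c3c(O)cc(O)cc3Cc3cc(O)cc(=O)o3)cc(=O)c12 | target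

## Step count and least certain steps

Total step count: 11 steps. Longest linear sequence: 11 steps (1 to 22); 3, 9, 12 and 15 enter as purchased reagents.

**Step 8 (key step).** The most likely failure is loss of site selectivity: the diene may add to the aryl-substituted alkyne or to both alkynes, or may stop at conjugate addition without ring closure, because both alkynes draw their activation from the same carbonyl group. The fallback sets out from 11, gives up the cycloaddition and takes ring A from a purchased arene. Purchasable 2,4-dimethoxy-6-methylbenzoic acid is converted with oxalyl chloride into 2,4-dimethoxy-6-methylbenzoyl chloride F1. Acyl Sonogashira coupling of F1 with 11 (PdCl2(PPh3)2, CuI, Et3N) should give 3-{2,4-dimethoxy-6-[(4-methoxy-2-oxo-2H-pyran-6-yl)methyl]phenyl}-1-(2,4-dimethoxy-6-methylphenyl)prop-2-yn-1-one F2. BCl3 should remove the chelated ortho methyl group to give 3-{2,4-dimethoxy-6-[(4-methoxy-2-oxo-2H-pyran-6-yl)methyl]phenyl}-1-(2-hydroxy-4-methoxy-6-methylphenyl)prop-2-yn-1-one F3. Diethylamine should close ring B as in step 10 to give 2-{2,4-dimethoxy-6-[(4-methoxy-2-oxo-2H-pyran-6-yl)methyl]phenyl}-7-methoxy-5-methyl-4H-chromen-4-one F4. BBr3 then cleaves all four methyl ethers, and the sequence comes back to the route at 22.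

**Step 7.** The most likely failure is decomposition of the unsaturated acid chloride, or conjugate addition of amine or chloride to the product under the coupling conditions, because the reagent and the diynone are both strong Michael acceptors. The fallback sets out from 8 and makes the ketone by oxidation instead of acylation. Racemic hexa-1,4-diyn-3-ol F5, made by adding HC≡CMgBr to but-2-ynal in THF at −78 °C, is coupled with 8 under Sonogashira conditions to give racemic 1-{2,4-dimethoxy-6-[(4-methoxy-2-oxo-2H-pyran-6-yl)methyl]phenyl}hexa-1,4-diyn-3-ol F6. Oxidation of the bis-propargylic alcohol with MnO2 in CH2Cl2 removes the only stereocentre and comes back to the route at 14; steps 5 to 7 are bypassed.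

**Step 9.** The most likely failure is addition of chloride across the boron-activated ynone in competition with demethylation, or partial cleavage of the ring D ether, since the complexed ynone is a strong electrophile. The fallback sets out from 18 and reverses the order of events so that the Lewis acid never meets an ynone. Diethylamine is added first to give (E)-3-(diethylamino)-3-{2,4-dimethoxy-6-[(4-methoxy-2-oxo-2H-pyran-6-yl)methyl]phenyl}-1-(4-hydroxy-2-methoxy-6-methylphenyl)prop-2-en-1-one F7, a vinylogous amide that is inert to chloride. BCl3 then removes the chelated methyl group, and the sequence comes back to the route at 20, which closes to 21 on gentle warming with loss of diethylamine.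

**Step 11.** The most likely failure is incomplete cleavage of the ring D methyl ether or of the hindered C2' ether, with degradation of the polyphenol on the long exposure needed to force it. The fallback sets out from 21 and divides the task between two mechanisms. LiI in pyridine at about 100 °C removes the ring D methyl group by substitution at carbon, the pyranone enolate being a good leaving group, to give 2-{2-[(4-hydroxy-2-oxo-2H-pyran-6-yl)methyl]-4,6-dimethoxyphenyl}-7-hydroxy-5-methyl-4H-chromen-4-one F8. A short treatment with BBr3 then cleaves only the two aryl methyl ethers and comes back to the route at 22.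

## Further compounds

F1 | step 8 | 2,4-dimethoxy-6-methylbenzoyl chloride | COc1cc(C)c(C(=O)Cl)c(OC)c1
F2 | step 8 | 3-{2,4-dimethoxy-6-[(4-methoxy-2-oxo-2H-pyran-6-yl)methyl]phenyl}-1-(2,4-dimethoxy-6-methylphenyl)prop-2-yn-1-one | Cc1cc(OC)cc(OC)c1C(=O)C#Cc1c(OC)cc(OC)cc1Cc1cc(OC)cc(=O)o1
F3 | step 8 | 3-{2,4-dimethoxy-6-[(4-methoxy-2-oxo-2H-pyran-6-yl)methyl]phenyl}-1-(2-hydroxy-4-methoxy-6-methylphenyl)prop-2-yn-1-one | Cc1cc(OC)cc(O)c1C(=O)C#Cc1c(OC)cc(OC)cc1Cc1cc(OC)cc(=O)o1
F4 | step 8 | 2-{2,4-dimethoxy-6-[(4-methoxy-2-oxo-2H-pyran-6-yl)methyl]phenyl}-7-methoxy-5-methyl-4H-chromen-4-one | Cc1cc(OC)cc2oc(-c3c(OC)cc(OC)cc3Cc3cc(OC)cc(=O)o3)cc(=O)c12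
F5 | step 7 | hexa-1,4-diyn-3-ol (racemic) | CC#CC(O)C#C
F6 | step 7 | 1-{2,4-dimethoxy-6-[(4-methoxy-2-oxo-2H-pyran-6-yl)methyl]phenyl}hexa-1,4-diyn-3-ol (racemic) | CC#CC(O)C#Cc1c(OC)cc(OC)cc1Cc1cc(OC)cc(=O)o1
F7 | step 9 | (E)-3-(diethylamino)-3-{2,4-dimethoxy-6-[(4-methoxy-2-oxo-2H-pyran-6-yl)methyl]phenyl}-1-(4-hydroxy-2-methoxy-6-methylphenyl)prop-2-en-1-one | CCN(CC)/C(=C/C(=O)c1c(C)cc(O)cc1OC)c1c(OC)cc(OC)cc1Cc1cc(OC)cc(=O)o1
F8 | step 11 | 2-{2-[(4-hydroxy-2-oxo-2H-pyran-6-yl)methyl]-4,6-dimethoxyphenyl}-7-hydroxy-5-methyl-4H-chromen-4-one | Cc1cc(O)cc2oc(-c3c(OC)cc(OC)cc3Cc3cc(O)cc(=O)o3)cc(=O)c12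
A1 | alternative 1 | 2-({6-[(4-hydroxy-2-oxo-2H-pyran-6-yl)methyl]-4-oxo-4H-pyran-2-yl}methyl)-7-methoxy-5-methyl-4H-chromen-4-one | Cc1cc(OC)cc2oc(Cc3cc(=O)cc(Cc4cc(O)cc(=O)o4)o3)cc(=O)c12
A2 | alternative 1 | 2-{2,4-dihydroxy-6-[(4-hydroxy-2-oxo-2H-pyran-6-yl)methyl]phenyl}-7-methoxy-5-methyl-4H-chromen-4-one | Cc1cc(OC)cc2oc(-c3c(O)cc(O)cc3Cc3cc(O)cc(=O)o3)cc(=O)c12
A3 | alternative 2 | (E)-1-diazo-3-[(4-methoxy-2-oxo-2H-pyran-6-yl)methyl]-4-(7-methoxy-5-methyl-4-oxo-4H-chromen-2-yl)but-3-en-2-one | [N-]=[N+]=CC(=O)/C(Cc1cc(OC)cc(=O)o1)=C/c1cc(=O)c2c(C)cc(OC)cc2o1
A4 | alternative 2 | ethoxyacetylene (ethoxyethyne) | C#COCC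
A5 | alternative 2 | 2-{4-ethoxy-2-hydroxy-6-[(4-methoxy-2-oxo-2H-pyran-6-yl)methyl]phenyl}-7-methoxy-5-methyl-4H-chromen-4-one | Cc1cc(OC)cc2oc(-c3c(O)cc(OCC)cc3Cc3cc(OC)cc(=O)o3)cc(=O)c12
A6 | alternative 3 | 1-(6-{2,4-dimethoxy-6-[(4-methoxy-2-oxo-2H-pyran-6-yl)methyl]phenyl}-4-oxo-4H-pyran-2-yl)pentane-2,4-dione | CC(=O)CC(=O)Cc1cc(=O)cc(-c2c(OC)cc(OC)cc2Cc2cc(OC)cc(=O)o2)o1
A7 | alternative 3 | 2-{2,4-dimethoxy-6-[(4-methoxy-2-oxo-2H-pyran-6-yl)methyl]phenyl}-7-hydroxy-5-methyl-4H-chromen-4-one | Cc1cc(O)cc2oc(-c3c(OC)cc(OC)cc3Cc3cc(OC)cc(=O)o3)cc(=O)c12
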